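**Retrosynthetic overview** (rings: A/C chromone, B catechol-derived benzene, D dioxane, E guaiacyl; C10 carries CH2OH, C11 carries ring E)
1. Target 24 ⇐ pentabenzyl ether 23 by global hydrogenolysis.
2. 23 ⇐ 2-benzyloxy-1,3-diketone 22 by closing ring C at O1–C8a. O1 sits on ring A carbon C8a, which is ortho (through C4a) to the C4 carbonyl, so a fluorine on C8a can be displaced by the enol oxygen of the C2 carbonyl; C3 already carries its oxygen.
3. 22 ⇐ C-acylation of the lithium enolate of ring A ketone 19 with benzodioxane acid chloride 20; 19 comes from 1,3,5-trifluorobenzene by SNAr, bromination, Br/Li exchange and Weinreb acylation.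
4. Benzodioxane acid 12 ⇐ α-hydroxy ketone 7 (O-benzyl-D-serine plus the ring E Grignard reagent) by Mitsunobu inversion at C10 with the 4-OH of methyl 3,4-dihydroxybenzoate, chelation-controlled reduction, and Mitsunobu closure with inversion at C11.
5. Ring order: ring D first (step 7), ring C last (step 14); rings A, B and E are bought as arenes.

Key step: step 14

Remark: diketone 22 is expected as a mixture of epimers at its central carbon (with some enol); this is of no consequence because that carbon becomes the sp2 carbon C3 in step 14.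

**Step 1**
Reactants: 1 4-bromo-2-methoxyphenol
Product: 2 1-(benzyloxy)-4-bromo-2-methoxybenzene
Conditions: BnBr, K2CO3, DMF, rt
Reagents that add atoms: benzyl bromide, BrCc1ccccc1
Why: Williamson etherification (SN2 of the potassium phenoxide on benzyl bromide) protects the ring E phenol as a benzyl ether that survives the organometallic, Mitsunobu and basic steps and falls in the final hydrogenolysis.

**Step 2**
Reactants: 3 O-benzyl-D-serine
Product: 4 (R)-3-(benzyloxy)-2-hydroxypropanoic acid
Conditions: NaNO2, 1 M aqueous H2SO4, 0 °C → rt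
Reagents that add atoms: water, O
Why: Diazotisation of the α-amino acid followed by carboxylate-assisted loss of nitrogen and attack of water runs through two successive inversions, so the hydroxy acid keeps the (R) configuration of D-serine while the benzyl ether is inert to cold dilute acid.

**Step 3**
Reactants: 4 (R)-3-(benzyloxy)-2-hydroxypropanoic acid
Product: 5 (R)-3-(benzyloxy)-2-hydroxy-N-methoxy-N-methylpropanamide
Conditions: MeNH(OMe)·HCl, EDC·HCl, HOBt, N-methylmorpholine, CH2Cl2, 0 °C → rt
Reagents that add atoms: N,O-dimethylhydroxylamine hydrochloride, CNOC.Cl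
Why: Carbodiimide/HOBt amide coupling, in which the HOBt ester acylates the hydroxylamine nitrogen much faster than the secondary hydroxyl and no base strong enough to epimerise the α-carbon is present.

**Step 4**
Reactants: 2 1-(benzyloxy)-4-bromo-2-methoxybenzene; 5 (R)-3-(benzyloxy)-2-hydroxy-N-methoxy-N-methylpropanamide
Product: 7 (R)-3-(benzyloxy)-1-[4-(benzyloxy)-3-methoxyphenyl]-2-hydroxypropan-1-one, via Grignard reagent 6 (not isolated)
Conditions: 2 (2.6 equiv), Mg, THF, 45 °C; then 5, THF, −20 → 0 °C; aqueous NH4Cl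
Reagents that add atoms: none
Why: Weinreb ketone synthesis, in which the first equivalent of Grignard reagent deprotonates the hydroxyl and a further one adds to the amide to give a magnesium-chelated tetrahedral intermediate that resists over-addition and enolisation until the quench, so the (R) centre is carried through unchanged.

**Step 5**
Reactants: 7 (R)-3-(benzyloxy)-1-[4-(benzyloxy)-3-methoxyphenyl]-2-hydroxypropan-1-one; 8 methyl 3,4-dihydroxybenzoate
Product: 9 methyl 4-{[(2S)-3-(benzyloxy)-1-[4-(benzyloxy)-3-methoxyphenyl]-1-oxopropan-2-yl]oxy}-3-hydroxybenzoate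
Conditions: PPh3, DIAD, 8 (1.5 equiv), THF, 0 °C → rt
Reagents that add atoms: none
Why: Mitsunobu etherification, in which the alkoxyphosphonium ion of the secondary alcohol is displaced in SN2 fashion by the more acidic 4-phenoxide (para to the ester) of the catechol, which fixes the silybin regiochemistry and inverts the carbinol carbon from (R) to the (S) configuration needed at C10.

**Step 6**
Reactants: 9 methyl 4-{[(2S)-3-(benzyloxy)-1-[4-(benzyloxy)-3-methoxyphenyl]-1-oxopropan-2-yl]oxy}-3-hydroxybenzoate
Product: 10 methyl 4-{[(1R,2S)-3-(benzyloxy)-1-[4-(benzyloxy)-3-methoxyphenyl]-1-hydroxypropan-2-yl]oxy}-3-hydroxybenzoate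
Conditions: Zn(BH4)2, Et2O–THF, −30 → 0 °C; aqueous NH4Cl
Reagents that add atoms: none
Why: Chelation-controlled (Cram-chelate) hydride reduction, in which zinc bridges the carbonyl oxygen and the α-aryloxy oxygen (anchored by the neighbouring zinc phenoxide) and hydride adds to the face opposite the CH2OBn group to give the (1R,2S) erythro alcohol, while the aryl ester is not reduced at low temperature and the minor epimer would be removed by chromatography.

**Step 7**
Reactants: 10 methyl 4-{[(1R,2S)-3-(benzyloxy)-1-[4-(benzyloxy)-3-methoxyphenyl]-1-hydroxypropan-2-yl]oxy}-3-hydroxybenzoate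
Product: 11 methyl (2S,3S)-3-[4-(benzyloxy)-3-methoxyphenyl]-2-[(benzyloxy)methyl]-2,3-dihydro-1,4-benzodioxine-6-carboxylate
Conditions: PPh3, DIAD, THF, 0 °C → rt
Reagents that add atoms: none
Why: Intramolecular Mitsunobu etherification, in which the free phenol displaces the activated benzylic oxygen with inversion (1R to 3S, 6-exo-tet) and closes ring D as the trans-(2S,3S) isomer, and any ionisation of the electron-rich benzylic centre would also collapse to this more stable trans ring.

**Step 8**
Reactants: 11 methyl (2S,3S)-3-[4-(benzyloxy)-3-methoxyphenyl]-2-[(benzyloxy)methyl]-2,3-dihydro-1,4-benzodioxine-6-carboxylate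
Product: 12 (2S,3S)-3-[4-(benzyloxy)-3-methoxyphenyl]-2-[(benzyloxy)methyl]-2,3-dihydro-1,4-benzodioxine-6-carboxylic acid
Conditions: LiOH·H2O, THF–MeOH–H2O, 45 °C; then 1 M HCl
Reagents that add atoms: lithium hydroxide, [Li+].[OH-]
Why: Saponification (acyl substitution by hydroxide) of the methyl ester, with neither dioxane stereocentre carrying an acidic hydrogen and the benzyl ethers inert to base.

**Step 9**
Reactants: 13 1,3,5-trifluorobenzene
Product: 14 1,3-bis(benzyloxy)-5-fluorobenzene
Conditions: BnOH (2.05 equiv), NaH (2.1 equiv), NMP, 0 → 100 °C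
Reagents that add atoms: benzyl alcohol, OCc1ccccc1
Why: Twofold nucleophilic aromatic substitution (addition–elimination) of fluoride by benzyloxide, in which each benzyloxy group introduced sits meta to the remaining C–F bonds and slows but does not block the second displacement, while the third is slower still, so two equivalents of alkoxide should stop at the fluoro bis-ether.

**Step 10**
Reactants: 14 1,3-bis(benzyloxy)-5-fluorobenzene
Product: 15 1,5-bis(benzyloxy)-2-bromo-3-fluorobenzene
Conditions: NBS (1.0 equiv), MeCN, 0 °C → rt, dark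
Reagents that add atoms: N-bromosuccinimide, O=C1CCC(=O)N1Br
Why: Electrophilic aromatic bromination at the carbon ortho to one benzyloxy group and para to the other, next to the small fluorine, which is favoured on steric grounds over the site flanked by two benzyloxy groups, as in formylations and halogenations of 5-substituted resorcinol diethers.

**Step 11**
Reactants: 16 (benzyloxy)acetyl chloride
Product: 17 2-(benzyloxy)-N-methoxy-N-methylacetamide
Conditions: MeNH(OMe)·HCl, Et3N, CH2Cl2, 0 °C → rt
Reagents that add atoms: N,O-dimethylhydroxylamine hydrochloride, CNOC.Cl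
Why: N-Acylation of the hydroxylamine by the acid chloride gives the Weinreb amide.

**Step 12**
Reactants: 15 1,5-bis(benzyloxy)-2-bromo-3-fluorobenzene; 17 2-(benzyloxy)-N-methoxy-N-methylacetamide
Product: 19 2-(benzyloxy)-1-[2,4-bis(benzyloxy)-6-fluorophenyl]ethan-1-one, via aryllithium 18 (not isolated)
Conditions: n-BuLi, THF, −78 °C; then 17, −78 → −40 °C; aqueous NH4Cl
Reagents that add atoms: none
Why: Bromine–lithium exchange at −78 °C is faster than benzylic deprotonation and gives a 2-fluoroaryllithium that does not lose LiF at this temperature, and its addition to the Weinreb amide (Weinreb ketone synthesis) stops at the chelated tetrahedral intermediate, which releases the ketone on quench.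

**Step 13**
Reactants: 12 (2S,3S)-3-[4-(benzyloxy)-3-methoxyphenyl]-2-[(benzyloxy)methyl]-2,3-dihydro-1,4-benzodioxine-6-carboxylic acid; 19 2-(benzyloxy)-1-[2,4-bis(benzyloxy)-6-fluorophenyl]ethan-1-one
Product: 22 2-(benzyloxy)-1-[2,4-bis(benzyloxy)-6-fluorophenyl]-3-{(2S,3S)-3-[4-(benzyloxy)-3-methoxyphenyl]-2-[(benzyloxy)methyl]-2,3-dihydro-1,4-benzodioxin-6-yl}propane-1,3-dione, via acid chloride 20 (not isolated), via lithium enolate 21 (not isolated)
Conditions: 12, (COCl)2, catalytic DMF, CH2Cl2, 0 °C → rt, then evaporation; 19 (2.0 equiv), LiN(SiMe3)2 (2.1 equiv), toluene–THF, −78 → 0 °C; then 20, 0 °C; aqueous NH4Cl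
Reagents that add atoms: none
Why: C-Acylation of a ketone lithium enolate by an aroyl chloride (crossed Claisen-type condensation), in which the aggregated lithium enolate in a toluene-rich medium reacts at carbon, the second equivalent of enolate deprotonates the more acidic diketone and shields it from further acylation, and the excess of ketone 19 is recovered.

**Step 14**
Reactants: 22 2-(benzyloxy)-1-[2,4-bis(benzyloxy)-6-fluorophenyl]-3-{(2S,3S)-3-[4-(benzyloxy)-3-methoxyphenyl]-2-[(benzyloxy)methyl]-2,3-dihydro-1,4-benzodioxin-6-yl}propane-1,3-dione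
Product: 23 3,5,7-tris(benzyloxy)-2-{(2S,3S)-3-[4-(benzyloxy)-3-methoxyphenyl]-2-[(benzyloxy)methyl]-2,3-dihydro-1,4-benzodioxin-6-yl}-4H-chromen-4-one (penta-O-benzyl-2,3-dehydrosilybin B)
Conditions: K2CO3 (3 equiv), dry DMF, 80 °C, N2
Reagents that add atoms: none
Why: Carbonate removes the central C–H of the 2-benzyloxy-1,3-diketone, and the enolate oxygen on the ring B side carbon (the future C2) adds to the fluorine-bearing ring A carbon C8a to give a Meisenheimer anion delocalised through C4a into the C4 carbonyl, from which fluoride is expelled (addition–elimination). The closest known reaction type is the base-mediated cyclisation of 1-(2-fluoroaryl)-1,3-diketones to chromones and flavones. Ring C closes by attack of oxygen on an aromatic sp2 carbon through a six-membered transition state, formally a 6-endo-trig addition to the C4a=C8a bond conjugated with C4=O. No stereocentre is formed, the central carbon of 22 becomes sp2 C3 with its benzyloxy group in place, and C10 and C11 carry no acidic hydrogen and are untouched by K2CO3. The step needs attack by oxygen and not carbon, by the correct enolate oxygen, and loss of fluoride and not of benzyloxide: attack by the enolate carbon or by the oxygen on C4 would give four-membered rings, and only C8a carries a good nucleofuge on a carbon activated by the ortho carbonyl. The two benzyloxy groups lie meta to C8a and place no extra electron density on the attacked carbon, so heating in dry DMF under nitrogen should suffice.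

**Step 15**
Reactants: 23 penta-O-benzyl-2,3-dehydrosilybin B
Product: 24 2,3-dehydrosilybin B
Conditions: H2 (1 atm), 10% palladium on carbon (Pd/C), THF–MeOH, rt
Reagents that add atoms: none
Why: Catalytic hydrogenolysis of four aryl benzyl ethers and the primary alkyl benzyl ether, in which the C2=C3 bond belongs to the aromatic pyranone and is not reduced and the ring-embedded secondary benzylic C11–O bond is cleaved far more slowly than the exocyclic O-benzyl groups, so the reaction is stopped after uptake of five equivalents of hydrogen.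

**Compound list**
1 | 4-bromo-2-methoxyphenol | COc1cc(Br)ccc1O | starting material
2 | 1-(benzyloxy)-4-bromo-2-methoxybenzene | COc1cc(Br)ccc1OCc1ccccc1 | intermediate
3 | O-benzyl-D-serine | N[C@H](COCc1ccccc1)C(=O)O | starting material
4 | (R)-3-(benzyloxy)-2-hydroxypropanoic acid | O[C@H](COCc1ccccc1)C(=O)O | intermediate
5 | (R)-3-(benzyloxy)-2-hydroxy-N-methoxy-N-methylpropanamide | O[C@H](COCc1ccccc1)C(=O)N(C)OC | intermediate
6 | [4-(benzyloxy)-3-methoxyphenyl]magnesium bromide | COc1cc([Mg]Br)ccc1OCc1ccccc1 | intermediate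
7 | (R)-3-(benzyloxy)-1-[4-(benzyloxy)-3-methoxyphenyl]-2-hydroxypropan-1-one | O[C@H](COCc1ccccc1)C(=O)c1ccc(OCc2ccccc2)c(OC)c1 | intermediate
8 | methyl 3,4-dihydroxybenzoate | COC(=O)c1ccc(O)c(O)c1 | starting material
9 | methyl 4-{[(2S)-3-(benzyloxy)-1-[4-(benzyloxy)-3-methoxyphenyl]-1-oxopropan-2-yl]oxy}-3-hydroxybenzoate | COC(=O)c1ccc(O[C@@H](COCc2ccccc2)C(=O)c2ccc(OCc3ccccc3)c(OC)c2)c(O)c1 | intermediate
10 | methyl 4-{[(1R,2S)-3-(benzyloxy)-1-[4-(benzyloxy)-3-methoxyphenyl]-1-hydroxypropan-2-yl]oxy}-3-hydroxybenzoate | COC(=O)c1ccc(O[C@@H](COCc2ccccc2)[C@H](O)c2ccc(OCc3ccccc3)c(OC)c2)c(O)c1 | intermediate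
11 | methyl (2S,3S)-3-[4-(benzyloxy)-3-methoxyphenyl]-2-[(benzyloxy)methyl]-2,3-dihydro-1,4-benzodioxine-6-carboxylate | COc1cc([C@@H]2Oc3cc(C(=O)OC)ccc3O[C@H]2COCc2ccccc2)ccc1OCc1ccccc1 | intermediate
12 | (2S,3S)-3-[4-(benzyloxy)-3-methoxyphenyl]-2-[(benzyloxy)methyl]-2,3-dihydro-1,4-benzodioxine-6-carboxylic acid | COc1cc([C@@H]2Oc3cc(C(=O)O)ccc3O[C@H]2COCc2ccccc2)ccc1OCc1ccccc1 | intermediate
13 | 1,3,5-trifluorobenzene | Fc1cc(F)cc(F)c1 | starting material
14 | 1,3-bis(benzyloxy)-5-fluorobenzene | Fc1cc(OCc2ccccc2)cc(OCc2ccccc2)c1 | intermediate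
15 | 1,5-bis(benzyloxy)-2-bromo-3-fluorobenzene | Fc1cc(OCc2ccccc2)cc(OCc2ccccc2)c1Br | intermediate
16 | (benzyloxy)acetyl chloride | O=C(Cl)COCc1ccccc1 | starting material
17 | 2-(benzyloxy)-N-methoxy-N-methylacetamide | CON(C)C(=O)COCc1ccccc1 | intermediate
18 | [2,4-bis(benzyloxy)-6-fluorophenyl]lithium | [Li]c1c(F)cc(OCc2ccccc2)cc1OCc1ccccc1 | intermediate
19 | 2-(benzyloxy)-1-[2,4-bis(benzyloxy)-6-fluorophenyl]ethan-1-one | O=C(COCc1ccccc1)c1c(F)cc(OCc2ccccc2)cc1OCc1ccccc1 | intermediate
20 | (2S,3S)-3-[4-(benzyloxy)-3-methoxyphenyl]-2-[(benzyloxy)methyl]-2,3-dihydro-1,4-benzodioxine-6-carbonyl chloride | COc1cc([C@@H]2Oc3cc(C(=O)Cl)ccc3O[C@H]2COCc2ccccc2)ccc1OCc1ccccc1 | intermediate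
21 | lithium (Z)-enolate of ketone 19 | [Li]O/C(=C\OCc1ccccc1)c1c(F)cc(OCc2ccccc2)cc1OCc1ccccc1 | intermediate
22 | 2-(benzyloxy)-1-[2,4-bis(benzyloxy)-6-fluorophenyl]-3-{(2S,3S)-3-[4-(benzyloxy)-3-methoxyphenyl]-2-[(benzyloxy)methyl]-2,3-dihydro-1,4-benzodioxin-6-yl}propane-1,3-dione | COc1cc([C@@H]2Oc3cc(C(=O)C(OCc4ccccc4)C(=O)c4c(F)cc(OCc5ccccc5)cc4OCc4ccccc4)ccc3O[C@H]2COCc2ccccc2)ccc1OCc1ccccc1 | intermediate
23 | penta-O-benzyl-2,3-dehydrosilybin B | COc1cc([C@@H]2Oc3cc(-c4oc5cc(OCc6ccccc6)cc(OCc6ccccc6)c5c(=O)c4OCc4ccccc4)ccc3O[C@H]2COCc2ccccc2)ccc1OCc1ccccc1 | intermediate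
24 | 2,3-dehydrosilybin B | COc1cc([C@@H]2Oc3cc(-c4oc5cc(O)cc(O)c5c(=O)c4O)ccc3O[C@H]2CO)ccc1O | target

**Total step count:** 15
**Longest linear sequence:** 10 steps (steps 2, 3, 4, 5, 6, 7, 8, 13, 14 and 15, from O-benzyl-D-serine 3)

**Steps most likely to fail**

Step 14. The addition of the enolate oxygen to C8a may be slow, because ring A is alkoxy-rich and its carbonyl is twisted by two ortho substituents. Retro-Claisen cleavage of the diketone by adventitious hydroxide or air oxidation of the enolate could then take over. The fallback closes ring C the classical way, with the ring oxygen already on ring A and O1–C2 made last; it sets out from acid 12 (as its chloride 20) and returns at 23. Houben–Hoesch acylation of phloroglucinol with (benzyloxy)acetonitrile (HCl, ZnCl2, Et2O, 0 °C; then hot water) should give 2-(benzyloxy)-1-(2,4,6-trihydroxyphenyl)ethan-1-one F1. Benzylation with BnBr (2.1 equiv) and K2CO3 in DMF leaves the hydrogen-bonded ortho hydroxyl free and should give 2-(benzyloxy)-1-[2,4-bis(benzyloxy)-6-hydroxyphenyl]ethan-1-one F2. Acylation of this phenol with 20 (pyridine, CH2Cl2) gives 3,5-bis(benzyloxy)-2-[(benzyloxy)acetyl]phenyl (2S,3S)-3-[4-(benzyloxy)-3-methoxyphenyl]-2-[(benzyloxy)methyl]-2,3-dihydro-1,4-benzodioxine-6-carboxylate F3. Baker–Venkataraman rearrangement with LiN(SiMe3)2 in THF (−78 → 0 °C) moves the aroyl group to the α-carbon and gives 2-(benzyloxy)-1-[2,4-bis(benzyloxy)-6-hydroxyphenyl]-3-{(2S,3S)-3-[4-(benzyloxy)-3-methoxyphenyl]-2-[(benzyloxy)methyl]-2,3-dihydro-1,4-benzodioxin-6-yl}propane-1,3-dione F4. Cyclodehydration with catalytic TsOH in toluene at 80 °C then gives 23.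

Step 5. Discrimination between the two phenols may be incomplete, or double alkylation may occur. The catechol may also be tied up by the phosphonium reagent, and enolisation of the α-aryloxy ketone could erode enantiopurity or eliminate benzyloxide. The fallback forms the aryl ether by SN2 alkylation at the less acidic amide stage; it sets out from Weinreb amide 5 and returns at ketone 9. Mesylation (MsCl, Et3N, CH2Cl2, 0 °C) gives (2R)-3-(benzyloxy)-1-[methoxy(methyl)amino]-1-oxopropan-2-yl methanesulfonate F5. With 8 and one equivalent of K2CO3 in DMF at 50 °C only the 4-phenoxide forms, and it displaces the mesylate with inversion to give methyl 4-{[(2S)-3-(benzyloxy)-1-[methoxy(methyl)amino]-1-oxopropan-2-yl]oxy}-3-hydroxybenzoate F6. Three equivalents of Grignard reagent 6 at −20 °C then give 9: the first equivalent deprotonates the phenol, which deactivates the benzoate, and the chelating Weinreb amide reacts faster than the aryl ester.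

Step 6. α-Chelation through the aryloxy oxygen competes with β-chelation through the CH2OBn oxygen and with an open Felkin-type transition state, which would lower the diastereoselectivity; the wrong epimer would lead to the cis ring in step 7. The fallback gives up stereospecific closure for a stereoconvergent one; it sets out from ketone 9 and returns at benzodioxane 11. Reduction with NaBH4 (MeOH–THF, 0 °C), with no demand on selectivity, gives 10 together with its epimer methyl 4-{[(1S,2S)-3-(benzyloxy)-1-[4-(benzyloxy)-3-methoxyphenyl]-1-hydroxypropan-2-yl]oxy}-3-hydroxybenzoate F7. Treating the mixture with BF3·OEt2 (CH2Cl2, −40 → 0 °C) ionises the benzylic alcohol to the cation stabilised by the para benzyloxy group. Reversible capture by the ortho phenol should favour the trans ring 11, in which both substituents are pseudo-equatorial; C10 is not touched.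

**Further compounds**
F1 | step 14 | 2-(benzyloxy)-1-(2,4,6-trihydroxyphenyl)ethan-1-one | O=C(COCc1ccccc1)c1c(O)cc(O)cc1O
F2 | step 14 | 2-(benzyloxy)-1-[2,4-bis(benzyloxy)-6-hydroxyphenyl]ethan-1-one | O=C(COCc1ccccc1)c1c(O)cc(OCc2ccccc2)cc1OCc1ccccc1
F3 | step 14 | 3,5-bis(benzyloxy)-2-[(benzyloxy)acetyl]phenyl (2S,3S)-3-[4-(benzyloxy)-3-methoxyphenyl]-2-[(benzyloxy)methyl]-2,3-dihydro-1,4-benzodioxine-6-carboxylate | COc1cc([C@@H]2Oc3cc(C(=O)Oc4cc(OCc5ccccc5)cc(OCc5ccccc5)c4C(=O)COCc4ccccc4)ccc3O[C@H]2COCc2ccccc2)ccc1OCc1ccccc1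
F4 | step 14 | 2-(benzyloxy)-1-[2,4-bis(benzyloxy)-6-hydroxyphenyl]-3-{(2S,3S)-3-[4-(benzyloxy)-3-methoxyphenyl]-2-[(benzyloxy)methyl]-2,3-dihydro-1,4-benzodioxin-6-yl}propane-1,3-dione | COc1cc([C@@H]2Oc3cc(C(=O)C(OCc4ccccc4)C(=O)c4c(O)cc(OCc5ccccc5)cc4OCc4ccccc4)ccc3O[C@H]2COCc2ccccc2)ccc1OCc1ccccc1
F5 | step 5 | (2R)-3-(benzyloxy)-1-[methoxy(methyl)amino]-1-oxopropan-2-yl methanesulfonate | CS(=O)(=O)O[C@H](COCc1ccccc1)C(=O)N(C)OC
F6 | step 5 | methyl 4-{[(2S)-3-(benzyloxy)-1-[methoxy(methyl)amino]-1-oxopropan-2-yl]oxy}-3-hydroxybenzoate | COC(=O)c1ccc(O[C@@H](COCc2ccccc2)C(=O)N(C)OC)c(O)c1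
F7 | step 6 | methyl 4-{[(1S,2S)-3-(benzyloxy)-1-[4-(benzyloxy)-3-methoxyphenyl]-1-hydroxypropan-2-yl]oxy}-3-hydroxybenzoate | COC(=O)c1ccc(O[C@@H](COCc2ccccc2)[C@@H](O)c2ccc(OCc3ccccc3)c(OC)c2)c(O)c1
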